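## Retrosynthetic overview
1. The last step is global hydrogenolysis of three benzyl ethers (17 → 18).
2. Both tertiary carbinols (each S) come from one double Hoppe–Aggarwal lithiation–borylation/oxidation. The reagent is the TIB ester of (S)-6-methylheptan-2-ol (5), made from (S)-propylene oxide, and the substrate is a bis(aryl-Bpin) diarylmethane (15).
3. The diarylmethane CH2 bridge is formed by a photochemical, meta-effect Friedel–Crafts benzylation. A 3-benzyloxy-4-bromobenzyl carbonate (11) benzylates the position para to OBn of its dibenzylated partner (12).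
4. No ring is constructed. Both arenes are commercial (4-bromo-3-hydroxybenzaldehyde is the only arene source), so the order of events is bridge first, then both stereocenters, then deprotection.

**Assumptions**
- (S)-Propylene oxide, isopentyl bromide, 4-bromo-3-hydroxybenzaldehyde and TIB-Cl are commercial.
- Lithiation–borylation of the secondary TIB ester proceeds with retention at lithiation and at borylation, then inversion at the 1,2-aryl shift. C–B oxidation is retentive. On that basis (S)-5 gives the (S)-carbinols.

## Route

**Step 1**
Reactants: 1 (S)-propylene oxide; 2 isopentylmagnesium bromide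
Product: 3 (2S)-6-methylheptan-2-ol
Conditions: CuI (10 mol%), THF, –30 → 0 °C
Reagents that add atoms: isopentylMgBr, CC(C)CC[Mg]Br
Why: Cu-catalysed Grignard opening of the epoxide at the unhindered CH2. No bond to the stereocenter is broken, so (S)-epoxide gives the (S)-alcohol.

**Step 2**
Reactants: 3; 4 2,4,6-triisopropylbenzoyl chloride
Product: 5 (2S)-6-methylheptan-2-yl 2,4,6-triisopropylbenzoate
Conditions: n-BuLi, THF, 0 °C; then 4; 0 °C → rt
Reagents that add atoms: TIB-Cl, CC(C)c1cc(C(C)C)c(C(=O)Cl)c(C(C)C)c1
Why: alkoxide acylation. It makes the Hoppe-type TIB ester needed for α-lithiation, with the stereocenter untouched.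

**Step 3**
Reactants: 6 4-bromo-3-hydroxybenzaldehyde; 7 benzyl bromide
Product: 8 3-(benzyloxy)-4-bromobenzaldehyde
Conditions: K2CO3, DMF, rt
Reagents that add atoms: BnBr, BrCc1ccccc1
Why: Williamson O-benzylation. The benzyl group is the phenol protecting group that survives the later organolithium, Pd, photochemical and oxidative steps.

**Step 4**
Reactants: 8
Product: 9 (3-(benzyloxy)-4-bromophenyl)methanol
Conditions: NaBH4, MeOH, 0 °C
Reagents that add atoms: none
Why: chemoselective aldehyde reduction.

**Step 5**
Reactants: 9; 10 methyl chloroformate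
Product: 11 (3-(benzyloxy)-4-bromophenyl)methyl methyl carbonate
Conditions: pyridine, CH2Cl2, 0 °C → rt
Reagents that add atoms: ClCO2Me, COC(=O)Cl
Why: acylation of the primary alcohol. The carbonate is a good photonucleofuge and removes its own proton as MeOH + CO2.

**Step 6**
Reactants: 9; 7 benzyl bromide
Product: 12 2-(benzyloxy)-1-bromo-4-[(benzyloxy)methyl]benzene
Conditions: NaH, THF/DMF, 0 °C → rt
Reagents that add atoms: BnBr, BrCc1ccccc1
Why: O-benzylation gives a nucleophilic arene partner whose benzylic position is a very poor photonucleofuge, so it cannot compete as an electrophile. The benzyl ether is removed together with the other benzyl groups at the end.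

**Step 7**
Reactants: 11 (1 equiv); 12 (4 equiv)
Product: 13 1-(benzyloxy)-2-bromo-4-{[3-(benzyloxy)-4-bromophenyl]methyl}-5-[(benzyloxy)methyl]benzene
Conditions: HFIP (0.02 M), hν (300 nm, Rayonet, Pyrex), 25 °C, N2, 12 h
Reagents that add atoms: none (byproducts MeOH and CO2)
Why: Proposed new method: photochemical meta-effect Friedel–Crafts benzylation. The mechanistic reasoning is as follows.
- Excitation of the 3-alkoxybenzyl carbonate shifts charge density to the benzylic carbon (the Zimmerman meta effect). Heterolysis of the C–O bond then gives a benzyl cation/carbonate ion pair, which HFIP stabilises.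
- The cation is trapped by the carbon of 12 that is para to OBn and ortho to CH2OBn. This places the bridge para to O on ring B and meta to Br, as in the target.
- The carbonate leaves as MeOH + CO2 and takes up the proton, so no acid builds up.
- Ground-state 11 has no resonance donor conjugated to the benzylic carbon, so it is inert until irradiated.
- The closest known reactions are meta-effect photosolvolysis of 3-alkoxybenzyl esters and Friedel–Crafts benzylation. No stereocenter is formed here.

**Step 8**
Reactants: 13; 14 bis(pinacolato)diboron
Product: 15 diarylmethane bis(aryl-Bpin): 2,2'-{[(benzyloxy)methyl-substituted]methylenebis[(benzyloxy)arene-diyl]}bis(pinacolborane), drawn in the list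
Conditions: PdCl2(dppf) (5 mol%), KOAc, 1,4-dioxane, 90 °C, 16 h
Reagents that add atoms: B2pin2, CC1(C)OB(OC1(C)C)B1OC(C)(C)C(C)(C)O1
Why: Miyaura borylation of both aryl bromides. The bromides sit ortho to OBn, and the resulting Bpin groups are the 1,2-migration partners for step 9.

**Step 9**
Reactants: 15; 5 (2.6 equiv)
Product: 16 bis(tertiary benzylic pinacol boronic ester), unisolated
Conditions: 5 with s-BuLi (2.5 equiv) and TMEDA (2.6 equiv), Et2O, –78 °C, 5 h; then 15 in THF, –78 °C → rt; then 40 °C, 16 h
Reagents that add atoms: none (the alkyl fragments of 5 are carried by the reactant)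
Why: Hoppe–Aggarwal lithiation–borylation (Matteson-type 1,2-metallate shift). Each aryl-Bpin is attacked by the lithiated TIB ester, and the aryl group shifts onto carbon anti to the carboxylate leaving group. Both tertiary centers are set from the single stereocenter of (S)-5, with only achiral TMEDA present.

**Step 10**
Reactants: 16
Product: 17 tri-O-benzyl diol
Conditions: 2 M NaOH, 30% H2O2, THF, 0 °C → rt, 4 h. Steps 9 and 10 can be telescoped in one flask.
Reagents that add atoms: hydrogen peroxide, OO
Why: oxidation of the C–B bond to C–OH with retention, giving the two (S) tertiary benzylic alcohols without carbocation intermediates.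

**Step 11**
Reactants: 17
Product: 18 Disydonol C
Conditions: H2 (1 atm), 10% Pd/C, solid NaHCO3, EtOAc, rt, 3 h
Reagents that add atoms: none (hydrogen only)
Why: hydrogenolysis of two aryl benzyl ethers and one primary benzyl ether. The tertiary carbinols are untouched under neutral, buffered conditions, so the stereocenters are not scrambled.

## Compound list
1 | (S)-propylene oxide | C[C@H]1CO1 | starting material
2 | isopentylmagnesium bromide | CC(C)CC[Mg]Br | starting material
3 | (2S)-6-methylheptan-2-ol | CC(C)CCC[C@H](C)O | intermediate
4 | 2,4,6-triisopropylbenzoyl chloride | CC(C)c1cc(C(C)C)c(C(=O)Cl)c(C(C)C)c1 | starting material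
5 | (2S)-6-methylheptan-2-yl 2,4,6-triisopropylbenzoate | CC(C)CCC[C@H](C)OC(=O)c1c(C(C)C)cc(C(C)C)cc1C(C)C | intermediate
6 | 4-bromo-3-hydroxybenzaldehyde | O=Cc1ccc(Br)c(O)c1 | starting material
7 | benzyl bromide | BrCc1ccccc1 | starting material
8 | 3-(benzyloxy)-4-bromobenzaldehyde | O=Cc1ccc(Br)c(OCc2ccccc2)c1 | intermediate
9 | (3-(benzyloxy)-4-bromophenyl)methanol | OCc1ccc(Br)c(OCc2ccccc2)c1 | intermediate
10 | methyl chloroformate | COC(=O)Cl | starting material
11 | (3-(benzyloxy)-4-bromophenyl)methyl methyl carbonate | COC(=O)OCc1ccc(Br)c(OCc2ccccc2)c1 | intermediate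
12 | 2-(benzyloxy)-1-bromo-4-[(benzyloxy)methyl]benzene | Brc1ccc(COCc2ccccc2)cc1OCc1ccccc1 | intermediate
13 | dibromodiarylmethane (three OBn groups) | Brc1ccc(Cc2cc(Br)c(OCc3ccccc3)cc2COCc2ccccc2)cc1OCc1ccccc1 | intermediate
14 | bis(pinacolato)diboron | CC1(C)OB(OC1(C)C)B1OC(C)(C)C(C)(C)O1 | starting material
15 | bis(aryl-Bpin) diarylmethane | CC1(C)OB(OC1(C)C)c1ccc(Cc2cc(B3OC(C)(C)C(C)(C)O3)c(OCc3ccccc3)cc2COCc2ccccc2)cc1OCc1ccccc1 | intermediate
16 | bis(tertiary benzylic Bpin) | CC(C)CCC[C@](C)(B4OC(C)(C)C(C)(C)O4)c1ccc(Cc2cc([C@@](C)(B5OC(C)(C)C(C)(C)O5)CCCC(C)C)c(OCc3ccccc3)cc2COCc2ccccc2)cc1OCc1ccccc1 | intermediate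
17 | tri-O-benzyl diol | CC(C)CCC[C@](C)(O)c1ccc(Cc2cc([C@@](C)(O)CCCC(C)C)c(OCc3ccccc3)cc2COCc2ccccc2)cc1OCc1ccccc1 | intermediate
18 | Disydonol C | CC(C)CCC[C@](C)(O)c1ccc(Cc2cc([C@@](C)(O)CCCC(C)C)c(O)cc2CO)cc1O | target

## Summary
- **Total steps:** 11 (10 isolations if steps 9 and 10 are telescoped).
- **Longest linear sequence:** 8 steps, from 6 through 8, 9, 11, 13, 15, 16 and 17 to 18.
- **Three steps most likely to fail:**
  1. **Step 7 (proposed new step).** Risks are aryl C–Br photolysis at 300 nm, self-condensation, and poor regioselectivity.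
     - Fallback: a known acid-mediated reductive Friedel–Crafts of aldehyde 8 with 12 (Et3SiH, TMSOTf or InBr3, CH2Cl2). This also removes the need for steps 4–5 on the electrophile arm.
  2. **Step 9.** The ortho-OBn aryl-Bpin groups are hindered, so the 1,2-shift may stall at the mono-adduct or the stereochemical course may differ from the assumption.
     - Fallback: switch to Clayden-type stereospecific lithiation/N→C aryl migration of the N-methyl-N-aryl carbamate of 3. The aryl groups would come from 13 by Buchwald amination. If the stereochemical course is the reverse of that assumed, start from (R)-propylene oxide.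
  3. **Step 11.** Hydrogenolysis may cleave or dehydrate the o-hydroxy tertiary benzylic carbinols.
     - Fallback: reductive debenzylation with Li-DTBB (lithium 4,4′-di-tert-butylbiphenylide), THF, –78 °C, which proceeds by electron transfer and does not cleave the tertiary alkoxide C–O bonds.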